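## Retrosynthetic overview

1. The target comes from its 2-(trimethylsilyl)ethyl ester with the ketone held as a silyl-protected alcohol; the two epimerisable ketone α-centres are unveiled only at the end.
2. Both rings come from one intramolecular Diels–Alder reaction of an acyclic (2E,7E,9E,11E)-tetraenoate. It forms the ring-fusion bond C3a–C7a and the quaternary–quaternary bond C4–C5, and sets four stereocentres from the two tether centres.
3. The tetraene comes from a late Negishi coupling at the diene single bond between a 14-carbon vinyl iodide (three stereocentres, enoate) and a 12-carbon dienyl iodide.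
4. The vinyl iodide is built by Cu-catalysed allylic ethylation, Marshall propargylation, hydrozirconation–iodination and Wittig olefination; the dienyl iodide by Sonogashira coupling and ethylcupration–iodination of a phenylbutenyne.
5. Ring order: no ring exists before the cycloaddition; the cyclohexene and the cyclopentane close in the same step.

Assumption: the catalysts of steps 2 and 4 induce in the sense known for their closest analogues (cinnamyl bromide, aryl-ynones); if either proves opposite, the antipodal ligand is used and nothing else changes.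

Bicyclic names use 1H-indene locants with the carboxyl carbon on C4.

## Route

**Vinyl iodide fragment: aldehyde branch**

Step 1
Reactants: 1 (2E)-1,4-dibromobut-2-ene
Product: 2 1-({[(2E)-4-bromobut-2-en-1-yl]oxy}methyl)-4-methoxybenzene
Conditions: 4-MeOC6H4CH2OH, NaH, THF, 0 °C to rt (3 equiv of 1)
Reagents that add atoms: 4-methoxybenzyl alcohol COc1ccc(CO)cc1
Why: Williamson ether synthesis (SN2 of the alkoxide at one primary allylic bromide, excess dibromide suppressing the bis-ether); no stereocentre is formed.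

Step 2
Reactants: 2 1-({[(2E)-4-bromobut-2-en-1-yl]oxy}methyl)-4-methoxybenzene
Product: 3 1-({[(2R)-2-ethylbut-3-en-1-yl]oxy}methyl)-4-methoxybenzene
Conditions: EtMgBr, CuBr·SMe2 (1 mol%), (S,R)-TaniaPhos (1.2 mol%), CH2Cl2, −75 °C
Reagents that add atoms: ethylmagnesium bromide CC[Mg]Br
Why: Copper-catalysed asymmetric allylic alkylation, in which the chiral ferrocenyl-diphosphine copper ethyl species attacks the γ-carbon anti to bromide (SN2') on one alkene face and so sets the ethyl-bearing centre as R.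

Step 3
Reactants: 3 1-({[(2R)-2-ethylbut-3-en-1-yl]oxy}methyl)-4-methoxybenzene
Product: 5 (2S)-2-{[(4-methoxybenzyl)oxy]methyl}butanal, via ozonide 4 (not isolated)
Conditions: O3, CH2Cl2, −78 °C (Sudan Red 7B end point); then PPh3, −78 °C to rt; used crude
Reagents that add atoms: ozone [O-][O+]=O
Why: Ozonolysis with reductive work-up cleaves only the terminal alkene (the dye end point spares the anisyl ring) and leaves the existing centre untouched, its descriptor changing from R to S by priority only.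

**Vinyl iodide fragment: mesylate branch**

Step 4
Reactants: 6 pent-3-yn-2-one
Product: 7 (2R)-pent-3-yn-2-ol
Conditions: RuCl[(R,R)-TsDPEN](p-cymene) (0.5 mol%), i-PrOH, rt
Reagents that add atoms: none
Why: Noyori asymmetric transfer hydrogenation, in which the ruthenium hydride/NH pair delivers hydrogen to one carbonyl face with the alkynyl group in the position an aryl group normally takes, giving the R alcohol.

Step 5
Reactants: 7 (2R)-pent-3-yn-2-ol
Product: 8 (2R)-pent-3-yn-2-yl methanesulfonate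
Conditions: MsCl, Et3N, CH2Cl2, −78 to 0 °C
Reagents that add atoms: methanesulfonyl chloride CS(=O)(=O)Cl
Why: O-sulfonylation breaks no bond to the stereocentre, so the configuration is retained.

**Vinyl iodide fragment: assembly**

Step 6
Reactants: 5 (2S)-2-{[(4-methoxybenzyl)oxy]methyl}butanal; 8 (2R)-pent-3-yn-2-yl methanesulfonate
Product: 10 (2S,3S,4S)-2-ethyl-1-[(4-methoxybenzyl)oxy]-4-methylhept-5-yn-3-ol, via allenylzinc 9 (not isolated)
Conditions: Pd(OAc)2 (5 mol%), PPh3 (5 mol%), Et2Zn (3 equiv), THF, −78 to −20 °C; aq NH4Cl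
Reagents that add atoms: none
Why: Marshall propargylation, in which zerovalent palladium displaces the mesylate anti (SN2'), transmetalation gives the chiral allenylzinc, and its cyclic SE2' addition to the aldehyde sets the methyl centre (net inversion of 8, 4S) and the carbinol centre (anti to methyl, 3S) under reagent control.

Step 7
Reactants: 10 (2S,3S,4S)-2-ethyl-1-[(4-methoxybenzyl)oxy]-4-methylhept-5-yn-3-ol
Product: 11 tert-butyl({(2S,3S,4S)-2-ethyl-1-[(4-methoxybenzyl)oxy]-4-methylhept-5-yn-3-yl}oxy)dimethylsilane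
Conditions: TBSOTf, 2,6-lutidine, CH2Cl2, −78 to 0 °C
Reagents that add atoms: tert-butyldimethylsilyl trifluoromethanesulfonate CC(C)(C)[Si](C)(C)OS(=O)(=O)C(F)(F)F
Why: Silyl ether formation with the reactive silyl triflate protects the hindered secondary alcohol without touching any stereocentre.

Step 8
Reactants: 11 tert-butyl({(2S,3S,4S)-2-ethyl-1-[(4-methoxybenzyl)oxy]-4-methylhept-5-yn-3-yl}oxy)dimethylsilane
Product: 13 tert-butyl({(2S,3S,4S,5E)-2-ethyl-6-iodo-1-[(4-methoxybenzyl)oxy]-4-methylhept-5-en-3-yl}oxy)dimethylsilane, via alkenylzirconocene 12 (not isolated)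
Conditions: Cp2Zr(H)Cl (2.5 equiv), THF, 50 °C; then I2, THF, 0 °C
Reagents that add atoms: iodine II
Why: Hydrozirconation–iodination, in which syn Zr–H addition equilibrated by excess hydride places zirconium on the methyl-bearing carbon remote from the branched centre and iodinolysis with retention gives the E 2-iodoalkene.

Step 9
Reactants: 13 tert-butyl({(2S,3S,4S,5E)-2-ethyl-6-iodo-1-[(4-methoxybenzyl)oxy]-4-methylhept-5-en-3-yl}oxy)dimethylsilane
Product: 14 (2S,3S,4S,5E)-3-{[tert-butyl(dimethyl)silyl]oxy}-2-ethyl-6-iodo-4-methylhept-5-en-1-ol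
Conditions: DDQ, CH2Cl2/pH 7 buffer (10:1), 0 °C
Reagents that add atoms: none
Why: Oxidative cleavage of the 4-methoxybenzyl ether (hydride abstraction by DDQ, then hydrolysis of the oxocarbenium ion) leaves the silyl ether and the vinyl iodide intact.

Step 10
Reactants: 14 (2S,3S,4S,5E)-3-{[tert-butyl(dimethyl)silyl]oxy}-2-ethyl-6-iodo-4-methylhept-5-en-1-ol
Product: 15 (2R,3S,4S,5E)-3-{[tert-butyl(dimethyl)silyl]oxy}-2-ethyl-6-iodo-4-methylhept-5-enal
Conditions: Dess–Martin periodinane, NaHCO3, CH2Cl2, 0 °C to rt; used crude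
Reagents that add atoms: none
Why: Dess–Martin oxidation under buffered non-basic conditions gives the α-branched aldehyde without epimerisation, the C2 descriptor becoming R by priority change only.

**Ylide branch**

Step 11
Reactants: 16 2-bromobutanoic acid (racemic)
Product: 17 2-(trimethylsilyl)ethyl 2-bromobutanoate (racemic)
Conditions: Me3SiCH2CH2OH, DCC, DMAP (cat.), CH2Cl2, 0 °C to rt
Reagents that add atoms: 2-(trimethylsilyl)ethanol C[Si](C)(C)CCO
Why: Steglich esterification installs an ester that can later be cleaved by fluoride at silicon, which matters because the final carboxyl sits between two quaternary carbons and cannot be saponified.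

Step 12
Reactants: 17 2-(trimethylsilyl)ethyl 2-bromobutanoate
Product: 18 triphenyl{1-[2-(trimethylsilyl)ethoxy]-1-oxobutan-2-yl}phosphonium bromide
Conditions: PPh3, toluene, 90 °C; salt filtered off
Reagents that add atoms: triphenylphosphine c1ccc(cc1)P(c1ccccc1)c1ccccc1
Why: SN2 quaternisation of the phosphine by the carbonyl-activated secondary bromide; the racemic centre becomes the ylide carbon next.

Step 13
Reactants: 18 triphenyl{1-[2-(trimethylsilyl)ethoxy]-1-oxobutan-2-yl}phosphonium bromide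
Product: 19 2-(trimethylsilyl)ethyl 2-(triphenylphosphoranylidene)butanoate
Conditions: aq NaOH (1 M), CH2Cl2, 0 °C
Reagents that add atoms: none
Why: Deprotonation of the acidic α-C–H gives the isolable ester-stabilised ylide.

Step 14
Reactants: 15 (2R,3S,4S,5E)-3-{[tert-butyl(dimethyl)silyl]oxy}-2-ethyl-6-iodo-4-methylhept-5-enal; 19 2-(trimethylsilyl)ethyl 2-(triphenylphosphoranylidene)butanoate
Product: 20 2-(trimethylsilyl)ethyl (2E,4S,5S,6S,7E)-5-{[tert-butyl(dimethyl)silyl]oxy}-2,4-diethyl-8-iodo-6-methylnona-2,7-dienoate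
Conditions: toluene, 80 °C
Reagents that add atoms: none
Why: Wittig olefination with a stabilised α-ethyl ylide is E-selective through reversible oxaphosphetane formation, and the base-free conditions preserve the adjacent stereocentre.

**Dienyl iodide fragment**

Step 15
Reactants: 21 ethynylbenzene
Product: 23 [(E)-2-iodoethenyl]benzene, via styrylzirconocene 22 (not isolated)
Conditions: Cp2Zr(H)Cl, THF, rt; then I2, 0 °C
Reagents that add atoms: iodine II
Why: Hydrozirconation–iodination (syn anti-Markovnikov Zr–H addition, iodinolysis with retention) gives the E vinyl iodide only.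

Step 16
Reactants: 23 [(E)-2-iodoethenyl]benzene; 24 ethynyl(trimethyl)silane
Product: 25 trimethyl[(3E)-4-phenylbut-3-en-1-yn-1-yl]silane
Conditions: PdCl2(PPh3)2 (2 mol%), CuI (4 mol%), Et3N, THF, rt
Reagents that add atoms: none
Why: Sonogashira coupling joins the sp2 and sp carbons with retention of the alkene geometry.

Step 17
Reactants: 25 trimethyl[(3E)-4-phenylbut-3-en-1-yn-1-yl]silane
Product: 26 [(1E)-but-1-en-3-yn-1-yl]benzene
Conditions: K2CO3, MeOH, rt
Reagents that add atoms: none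
Why: Methoxide-mediated protodesilylation frees the terminal alkyne needed for carbometalation.

Step 18
Reactants: 26 [(1E)-but-1-en-3-yn-1-yl]benzene
Product: 28 [(1E,3E)-3-ethyl-4-iodobuta-1,3-dien-1-yl]benzene, via dienylcopper 27 (not isolated)
Conditions: EtMgBr, CuBr·SMe2, Et2O/Me2S, −45 to −20 °C; then I2, THF, −40 to 0 °C
Reagents that add atoms: ethylmagnesium bromide CC[Mg]Br; iodine II
Why: Normant carbocupration adds ethyl and copper syn across the terminal alkyne (ethyl to the internal carbon, copper to the terminus), so copper and then iodine (iodinolysis with retention) sit cis to ethyl and trans to the styryl group.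

**Fragment coupling and endgame**

Step 19
Reactants: 28 [(1E,3E)-3-ethyl-4-iodobuta-1,3-dien-1-yl]benzene; 20 2-(trimethylsilyl)ethyl (2E,4S,5S,6S,7E)-5-{[tert-butyl(dimethyl)silyl]oxy}-2,4-diethyl-8-iodo-6-methylnona-2,7-dienoate
Product: 31 2-(trimethylsilyl)ethyl (2E,4S,5S,6S,7E,9E,11E)-5-{[tert-butyl(dimethyl)silyl]oxy}-2,4,10-triethyl-6,8-dimethyl-12-phenyldodeca-2,7,9,11-tetraenoate, via dienyllithium 29 (not isolated), via dienylzinc chloride 30 (not isolated)
Conditions: 28, t-BuLi (2 equiv), Et2O, −78 °C; ZnCl2, THF, −78 to 0 °C; then 20, Pd(PPh3)4 (5 mol%), THF, rt, dark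
Reagents that add atoms: none
Why: Negishi cross-coupling (iodine–lithium exchange, transmetalation to zinc, oxidative addition of zerovalent palladium into the C–I bond of 20, reductive elimination) joins the two halves with retention of both alkene geometries, and the organozinc tolerates the ester.

Step 20
Reactants: 31 2-(trimethylsilyl)ethyl (2E,4S,5S,6S,7E,9E,11E)-5-{[tert-butyl(dimethyl)silyl]oxy}-2,4,10-triethyl-6,8-dimethyl-12-phenyldodeca-2,7,9,11-tetraenoate
Product: 32 2-(trimethylsilyl)ethyl (1S,2S,3S,3aR,4R,5S,7aR)-2-{[tert-butyl(dimethyl)silyl]oxy}-3,4,5-triethyl-1,7-dimethyl-5-[(E)-2-phenylethenyl]-2,3,3a,4,5,7a-hexahydro-1H-indene-4-carboxylate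
Conditions: toluene (0.01 M), BHT, 140 °C, sealed tube
Reagents that add atoms: none
Why: Thermal intramolecular Diels–Alder reaction with the ester endo, in which allylic 1,3-strain holds the C–H bonds of both tether stereocentres in the plane of the neighbouring alkene (against the C8 methyl and the C2 ethyl), so the diene is attacked anti to the C6 methyl and the trans-fused adduct forms with new centres 3aR, 4R, 5S and 7aR, the two ethyl groups cis and styryl cis to the ester.

Step 21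
Reactants: 32 2-(trimethylsilyl)ethyl (1S,2S,3S,3aR,4R,5S,7aR)-2-{[tert-butyl(dimethyl)silyl]oxy}-3,4,5-triethyl-1,7-dimethyl-5-[(E)-2-phenylethenyl]-2,3,3a,4,5,7a-hexahydro-1H-indene-4-carboxylate
Product: 33 2-(trimethylsilyl)ethyl (1S,2S,3S,3aR,4R,5S,7aR)-3,4,5-triethyl-2-hydroxy-1,7-dimethyl-5-[(E)-2-phenylethenyl]-2,3,3a,4,5,7a-hexahydro-1H-indene-4-carboxylate
Conditions: HF·pyridine, pyridine, THF, 0 °C to rt
Reagents that add atoms: none
Why: Buffered HF cleaves the Si–O bond of the silyl ether, while the 2-(trimethylsilyl)ethyl ester, which needs unsolvated fluoride, and the alkenes survive.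

Step 22
Reactants: 33 2-(trimethylsilyl)ethyl (1S,2S,3S,3aR,4R,5S,7aR)-3,4,5-triethyl-2-hydroxy-1,7-dimethyl-5-[(E)-2-phenylethenyl]-2,3,3a,4,5,7a-hexahydro-1H-indene-4-carboxylate
Product: 34 2-(trimethylsilyl)ethyl (1S,3S,3aR,4R,5S,7aR)-3,4,5-triethyl-1,7-dimethyl-2-oxo-5-[(E)-2-phenylethenyl]-2,3,3a,4,5,7a-hexahydro-1H-indene-4-carboxylate
Conditions: Dess–Martin periodinane, NaHCO3, CH2Cl2, rt
Reagents that add atoms: none
Why: Dess–Martin oxidation gives the cyclopentanone under neutral conditions, and both α-centres already have the all-trans arrangement that is also the thermodynamic one, so later enolisation cannot erode them.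

Step 23
Reactants: 34 2-(trimethylsilyl)ethyl (1S,3S,3aR,4R,5S,7aR)-3,4,5-triethyl-1,7-dimethyl-2-oxo-5-[(E)-2-phenylethenyl]-2,3,3a,4,5,7a-hexahydro-1H-indene-4-carboxylate
Product: 35 (1S,3S,3aR,4R,5S,7aR)-3,4,5-triethyl-1,7-dimethyl-2-oxo-5-[(E)-2-phenylethenyl]-2,3,3a,4,5,7a-hexahydro-1H-indene-4-carboxylic acid
Conditions: TBAF, THF, 0 °C to rt; dilute HCl work-up
Reagents that add atoms: none
Why: Fluoride attacks silicon and the ester fragments (loss of fluorotrimethylsilane and ethene), which frees the neopentyl-type acid without any attack at the shielded carbonyl.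

## Compound list

1 | (2E)-1,4-dibromobut-2-ene | BrC/C=C/CBr | starting material
2 | 1-({[(2E)-4-bromobut-2-en-1-yl]oxy}methyl)-4-methoxybenzene | COc1ccc(COC/C=C/CBr)cc1 | intermediate
3 | 1-({[(2R)-2-ethylbut-3-en-1-yl]oxy}methyl)-4-methoxybenzene | C=C[C@@H](CC)COCc1ccc(OC)cc1 | intermediate
4 | 3-{(2S)-1-[(4-methoxybenzyl)oxy]butan-2-yl}-1,2,4-trioxolane (ring carbon epimers) | C1OOC(O1)[C@@H](CC)COCc1ccc(OC)cc1 | intermediate
5 | (2S)-2-{[(4-methoxybenzyl)oxy]methyl}butanal | O=C[C@@H](CC)COCc1ccc(OC)cc1 | intermediate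
6 | pent-3-yn-2-one | CC#CC(C)=O | starting material
7 | (2R)-pent-3-yn-2-ol | CC#C[C@@H](C)O | intermediate
8 | (2R)-pent-3-yn-2-yl methanesulfonate | CC#C[C@@H](C)OS(C)(=O)=O | intermediate
9 | ethyl[(aS)-penta-2,3-dien-2-yl]zinc | CC[Zn]C(C)=[C@@]=C([H])C | intermediate
10 | (2S,3S,4S)-2-ethyl-1-[(4-methoxybenzyl)oxy]-4-methylhept-5-yn-3-ol | CC#C[C@H](C)[C@H](O)[C@@H](CC)COCc1ccc(OC)cc1 | intermediate
11 | tert-butyl({(2S,3S,4S)-2-ethyl-1-[(4-methoxybenzyl)oxy]-4-methylhept-5-yn-3-yl}oxy)dimethylsilane | CC#C[C@H](C)[C@H](O[Si](C)(C)C(C)(C)C)[C@@H](CC)COCc1ccc(OC)cc1 | intermediate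
12 | chlorobis(cyclopentadienyl)[(2E,4S,5S,6S)-5-{[tert-butyl(dimethyl)silyl]oxy}-6-ethyl-7-[(4-methoxybenzyl)oxy]-4-methylhept-2-en-2-yl]zirconium (cyclopentadienyl drawn σ-bonded) | Cl[Zr](C1C=CC=C1)(C1C=CC=C1)/C(C)=C/[C@H](C)[C@H](O[Si](C)(C)C(C)(C)C)[C@@H](CC)COCc1ccc(OC)cc1 | intermediate
13 | tert-butyl({(2S,3S,4S,5E)-2-ethyl-6-iodo-1-[(4-methoxybenzyl)oxy]-4-methylhept-5-en-3-yl}oxy)dimethylsilane | I/C(C)=C/[C@H](C)[C@H](O[Si](C)(C)C(C)(C)C)[C@@H](CC)COCc1ccc(OC)cc1 | intermediate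
14 | (2S,3S,4S,5E)-3-{[tert-butyl(dimethyl)silyl]oxy}-2-ethyl-6-iodo-4-methylhept-5-en-1-ol | I/C(C)=C/[C@H](C)[C@H](O[Si](C)(C)C(C)(C)C)[C@@H](CC)CO | intermediate
15 | (2R,3S,4S,5E)-3-{[tert-butyl(dimethyl)silyl]oxy}-2-ethyl-6-iodo-4-methylhept-5-enal | I/C(C)=C/[C@H](C)[C@H](O[Si](C)(C)C(C)(C)C)[C@@H](CC)C=O | intermediate
16 | 2-bromobutanoic acid (racemic) | CCC(Br)C(=O)O | starting material
17 | 2-(trimethylsilyl)ethyl 2-bromobutanoate (racemic) | CCC(Br)C(=O)OCC[Si](C)(C)C | intermediate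
18 | triphenyl{1-[2-(trimethylsilyl)ethoxy]-1-oxobutan-2-yl}phosphonium bromide | CCC(C(=O)OCC[Si](C)(C)C)[P+](c1ccccc1)(c1ccccc1)c1ccccc1.[Br-] | intermediate
19 | 2-(trimethylsilyl)ethyl 2-(triphenylphosphoranylidene)butanoate | CCC(C(=O)OCC[Si](C)(C)C)=P(c1ccccc1)(c1ccccc1)c1ccccc1 | intermediate
20 | 2-(trimethylsilyl)ethyl (2E,4S,5S,6S,7E)-5-{[tert-butyl(dimethyl)silyl]oxy}-2,4-diethyl-8-iodo-6-methylnona-2,7-dienoate | I/C(C)=C/[C@H](C)[C@H](O[Si](C)(C)C(C)(C)C)[C@@H](CC)/C=C(CC)/C(=O)OCC[Si](C)(C)C | intermediate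
21 | ethynylbenzene | C#Cc1ccccc1 | starting material
22 | chlorobis(cyclopentadienyl)[(E)-2-phenylethenyl]zirconium (cyclopentadienyl drawn σ-bonded) | Cl[Zr](C1C=CC=C1)(C1C=CC=C1)/C=C/c1ccccc1 | intermediate
23 | [(E)-2-iodoethenyl]benzene | I/C=C/c1ccccc1 | intermediate
24 | ethynyl(trimethyl)silane | C#C[Si](C)(C)C | starting material
25 | trimethyl[(3E)-4-phenylbut-3-en-1-yn-1-yl]silane | C[Si](C)(C)C#C/C=C/c1ccccc1 | intermediate
26 | [(1E)-but-1-en-3-yn-1-yl]benzene | C#C/C=C/c1ccccc1 | intermediate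
27 | [(1E,3E)-2-ethyl-4-phenylbuta-1,3-dien-1-yl]copper | [Cu]/C=C(CC)/C=C/c1ccccc1 | intermediate
28 | [(1E,3E)-3-ethyl-4-iodobuta-1,3-dien-1-yl]benzene | I/C=C(CC)/C=C/c1ccccc1 | intermediate
29 | [(1E,3E)-2-ethyl-4-phenylbuta-1,3-dien-1-yl]lithium | [Li]/C=C(CC)/C=C/c1ccccc1 | intermediate
30 | chloro[(1E,3E)-2-ethyl-4-phenylbuta-1,3-dien-1-yl]zinc | Cl[Zn]/C=C(CC)/C=C/c1ccccc1 | intermediate
31 | 2-(trimethylsilyl)ethyl (2E,4S,5S,6S,7E,9E,11E)-5-{[tert-butyl(dimethyl)silyl]oxy}-2,4,10-triethyl-6,8-dimethyl-12-phenyldodeca-2,7,9,11-tetraenoate | c1ccccc1/C=C/C(CC)=C/C(C)=C/[C@H](C)[C@H](O[Si](C)(C)C(C)(C)C)[C@@H](CC)/C=C(CC)/C(=O)OCC[Si](C)(C)C | intermediate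
32 | 2-(trimethylsilyl)ethyl (1S,2S,3S,3aR,4R,5S,7aR)-2-{[tert-butyl(dimethyl)silyl]oxy}-3,4,5-triethyl-1,7-dimethyl-5-[(E)-2-phenylethenyl]-2,3,3a,4,5,7a-hexahydro-1H-indene-4-carboxylate | CC[C@@H]1[C@@H](O[Si](C)(C)C(C)(C)C)[C@@H](C)[C@@H]2C(C)=C[C@@](/C=C/c3ccccc3)(CC)[C@](CC)(C(=O)OCC[Si](C)(C)C)[C@H]21 | intermediate
33 | 2-(trimethylsilyl)ethyl (1S,2S,3S,3aR,4R,5S,7aR)-3,4,5-triethyl-2-hydroxy-1,7-dimethyl-5-[(E)-2-phenylethenyl]-2,3,3a,4,5,7a-hexahydro-1H-indene-4-carboxylate | CC[C@@H]1[C@@H](O)[C@@H](C)[C@@H]2C(C)=C[C@@](/C=C/c3ccccc3)(CC)[C@](CC)(C(=O)OCC[Si](C)(C)C)[C@H]21 | intermediate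
34 | 2-(trimethylsilyl)ethyl (1S,3S,3aR,4R,5S,7aR)-3,4,5-triethyl-1,7-dimethyl-2-oxo-5-[(E)-2-phenylethenyl]-2,3,3a,4,5,7a-hexahydro-1H-indene-4-carboxylate | CC[C@@H]1C(=O)[C@@H](C)[C@@H]2C(C)=C[C@@](/C=C/c3ccccc3)(CC)[C@](CC)(C(=O)OCC[Si](C)(C)C)[C@H]21 | intermediate
35 | (1S,3S,3aR,4R,5S,7aR)-3,4,5-triethyl-1,7-dimethyl-2-oxo-5-[(E)-2-phenylethenyl]-2,3,3a,4,5,7a-hexahydro-1H-indene-4-carboxylic acid | CC[C@@H]1C(=O)[C@@H](C)[C@@H]2C(C)=C[C@@](/C=C/c3ccccc3)(CC)[C@](CC)(C(=O)O)[C@H]21 | target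

## Step count and risks

Total step count: 23.
Longest linear sequence: 14 steps (1, 2, 3, 6, 7, 8, 9, 10, 14, 19, 20, 21, 22, 23).

**Step 20 (intramolecular Diels–Alder).** Two adjacent quaternary centres are formed from a diene with an inside ethyl group; the heat needed may let a 1,5-hydrogen shift of the triene compete. The fallback makes the dienophile more electron-poor instead of heating harder, and sets out from 31. i-Bu2AlH (CH2Cl2, −78 °C) reduces the ester to the tetraenol F1, and MnO2 (CH2Cl2, rt) gives the tetraenal F2. Me2AlCl (CH2Cl2, −78 to −20 °C) then drives the same endo-selective cycloaddition at low temperature to the bicyclic aldehyde F3. Pinnick oxidation (NaClO2, NaH2PO4, 2-methylbut-2-ene, t-BuOH/H2O) gives the silyl ether acid F4, HF·pyridine gives the hydroxy acid F5, and Dess–Martin oxidation of F5 comes back to the route at 35.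

**Step 18 (ethylcupration of the conjugated enyne).** Deprotonation of the acidic alkyne C–H or a loss of regiocontrol would cost the fragment. The fallback sets out from 26. BBr3 (CH2Cl2, −78 °C) adds syn across the alkyne to give the dibromoborane F6, which pinacol and Et3N convert into the bromodienyl boronate F7. Negishi coupling with EtZnBr and Pd(P(t-Bu)3)2 (THF, rt) replaces bromine by ethyl with retention and gives the ethyldienyl boronate F8. Suzuki–Miyaura coupling of F8 with 20 (Pd(PPh3)4, aq K3PO4, THF, 40 °C) comes back to the route at 31, bypassing 28.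

**Step 19 (Negishi fragment coupling).** The dienyllithium may add to styrene units or the hindered coupling may stall and give homocoupling. The fallback sets out from 28. After the same iodine–lithium exchange to 29, Bu3SnCl (−78 °C to rt) gives the dienylstannane F9, which is purified. F9 is then joined to 20 by a copper-assisted Stille coupling (Pd(PPh3)4, CuCl, LiCl, DMSO, rt to 50 °C), coming back to the route at 31.

## Further compounds

F1 | step 20 | (2E,4S,5S,6S,7E,9E,11E)-5-{[tert-butyl(dimethyl)silyl]oxy}-2,4,10-triethyl-6,8-dimethyl-12-phenyldodeca-2,7,9,11-tetraen-1-ol | c1ccccc1/C=C/C(CC)=C/C(C)=C/[C@H](C)[C@H](O[Si](C)(C)C(C)(C)C)[C@@H](CC)/C=C(CC)/CO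
F2 | step 20 | (2E,4S,5S,6S,7E,9E,11E)-5-{[tert-butyl(dimethyl)silyl]oxy}-2,4,10-triethyl-6,8-dimethyl-12-phenyldodeca-2,7,9,11-tetraenal | c1ccccc1/C=C/C(CC)=C/C(C)=C/[C@H](C)[C@H](O[Si](C)(C)C(C)(C)C)[C@@H](CC)/C=C(CC)/C=O
F3 | step 20 | (1S,2S,3S,3aR,4R,5S,7aR)-2-{[tert-butyl(dimethyl)silyl]oxy}-3,4,5-triethyl-1,7-dimethyl-5-[(E)-2-phenylethenyl]-2,3,3a,4,5,7a-hexahydro-1H-indene-4-carbaldehyde | CC[C@@H]1[C@@H](O[Si](C)(C)C(C)(C)C)[C@@H](C)[C@@H]2C(C)=C[C@@](/C=C/c3ccccc3)(CC)[C@](CC)(C=O)[C@H]21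
F4 | step 20 | (1S,2S,3S,3aR,4R,5S,7aR)-2-{[tert-butyl(dimethyl)silyl]oxy}-3,4,5-triethyl-1,7-dimethyl-5-[(E)-2-phenylethenyl]-2,3,3a,4,5,7a-hexahydro-1H-indene-4-carboxylic acid | CC[C@@H]1[C@@H](O[Si](C)(C)C(C)(C)C)[C@@H](C)[C@@H]2C(C)=C[C@@](/C=C/c3ccccc3)(CC)[C@](CC)(C(=O)O)[C@H]21
F5 | step 20 | (1S,2S,3S,3aR,4R,5S,7aR)-3,4,5-triethyl-2-hydroxy-1,7-dimethyl-5-[(E)-2-phenylethenyl]-2,3,3a,4,5,7a-hexahydro-1H-indene-4-carboxylic acid | CC[C@@H]1[C@@H](O)[C@@H](C)[C@@H]2C(C)=C[C@@](/C=C/c3ccccc3)(CC)[C@](CC)(C(=O)O)[C@H]21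
F6 | step 18 | dibromo[(1Z,3E)-2-bromo-4-phenylbuta-1,3-dien-1-yl]borane | BrB(Br)/C=C(Br)/C=C/c1ccccc1
F7 | step 18 | 2-[(1Z,3E)-2-bromo-4-phenylbuta-1,3-dien-1-yl]-4,4,5,5-tetramethyl-1,3,2-dioxaborolane | CC1(C)OB(OC1(C)C)/C=C(Br)/C=C/c1ccccc1
F8 | step 18 | 2-[(1E,3E)-2-ethyl-4-phenylbuta-1,3-dien-1-yl]-4,4,5,5-tetramethyl-1,3,2-dioxaborolane | CC1(C)OB(OC1(C)C)/C=C(CC)/C=C/c1ccccc1
F9 | step 19 | tributyl[(1E,3E)-2-ethyl-4-phenylbuta-1,3-dien-1-yl]stannane | CCCC[Sn](CCCC)(CCCC)/C=C(CC)/C=C/c1ccccc1
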